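Ring B is disconnected into dimethyl malonate and an aryl enedione. The key step exploits the 1,3-relationship of the C3' and C5' oxygens and the one-carbon substituent at C2': malonate supplies C2' and C3', and a prenylated acetyl unit supplies C4'–C6'. In one operation the malonate anion adds to the alkene CH next to the ring-A aroyl group (bond C1'–C2') and the acetyl methyl then closes onto a malonate ester (bond C3'–C4'), giving ring B as a cyclohexane-1,3-dione carboxylate with every substituent already in place. The precursor is the (E)-enedione ArCO–CH=C(prenyl)–COCH3 carrying the brominated, MOM-protected ring A; dehydrogenation and redox adjustment then finish the target.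

Key step: step 9

Remark: the target has no stereocentre and no stereogenic double bond, so it is achiral and no enantiocontrol is needed; the stereocentres that appear in 11, 14–17 and 20 are racemic and are all erased later.
Remark: Ar = 3-bromo-6-methoxy-2-(methoxymethoxy)-4-methylphenyl (ring A, phenol as MOM ether); prenyl = 3-methylbut-2-en-1-yl.

Step 1
Reactants: 1 3,5-dimethoxytoluene
Product: 3 1-(2,6-dimethoxy-4-methylphenyl)ethan-1-one, via aryllithium 2 (not isolated)
Conditions: n-BuLi, TMEDA, THF, 0 °C → rt; then MeC(O)N(OMe)Me, −78 °C → rt; H2O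
Reagents that add atoms: N-methoxy-N-methylacetamide, CC(=O)N(C)OC
Why: Directed ortho-lithiation occurs at C4, the only position flanked by both methoxy groups, and Weinreb acylation of the aryllithium stops at the ketone; an electrophilic (Friedel–Crafts) acetylation is avoided because it would enter ortho to the methyl group.

Step 2
Reactants: 3 1-(2,6-dimethoxy-4-methylphenyl)ethan-1-one
Product: 4 1-(3-bromo-2,6-dimethoxy-4-methylphenyl)ethan-1-one
Conditions: NBS (1.0 equiv), MeCN, 0 °C → rt, dark
Reagents that add atoms: N-bromosuccinimide, O=C1CCC(=O)N1Br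
Why: Electrophilic aromatic bromination: the two open ring positions are equivalent and each is activated by an ortho and a para methoxy group, so a single monobromide should form, and without acid NBS attacks the activated ring faster than the ketone α-position.

Step 3
Reactants: 4 1-(3-bromo-2,6-dimethoxy-4-methylphenyl)ethan-1-one
Product: 5 1-(3-bromo-2-hydroxy-6-methoxy-4-methylphenyl)ethan-1-one
Conditions: BCl3 (1.2 equiv), CH2Cl2, −78 → 0 °C; then H2O
Reagents that add atoms: none
Why: Carbonyl-directed Lewis-acid ether cleavage: boron held by the acetyl oxygen reaches only the ortho methoxy groups, and the one wedged between bromine and the acetyl group is twisted out of the ring plane, so its oxygen is the more basic and its demethylation relieves strain, which should leave the C6 methoxy intact.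

Step 4
Reactants: 5 1-(3-bromo-2-hydroxy-6-methoxy-4-methylphenyl)ethan-1-one
Product: 6 1-[3-bromo-6-methoxy-2-(methoxymethoxy)-4-methylphenyl]ethan-1-one
Conditions: NaH (1.05 equiv), DMF, 0 °C; MOMCl, 0 °C → rt
Reagents that add atoms: chloromethyl methyl ether, COCCl
Why: Williamson-type O-alkylation of the sodium phenoxide; the phenol is far more acidic than the acetyl methyl group, so one equivalent of base should give only the aryl MOM ether.

Step 5
Reactants: 6 1-[3-bromo-6-methoxy-2-(methoxymethoxy)-4-methylphenyl]ethan-1-one
Product: 7 (2E)-1-Ar-3-(dimethylamino)prop-2-en-1-one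
Conditions: Me2NCH(OMe)2 (neat), 110 °C
Reagents that add atoms: N,N-dimethylformamide dimethyl acetal, COC(OC)N(C)C
Why: Amide-acetal condensation at the only enolisable position, the acetyl methyl group, gives the push–pull enaminone in its stable E form under neutral conditions that the MOM ether and the aryl bromide tolerate.

Step 6
Reactants: 7 (2E)-1-Ar-3-(dimethylamino)prop-2-en-1-one
Product: 8 2-Ar-2-oxoacetaldehyde (arylglyoxal)
Conditions: O3, CH2Cl2, −78 °C (to consumption of 7); then Me2S, −78 °C → rt
Reagents that add atoms: ozone, [O-][O+]=O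
Why: Ozonolysis of the electron-rich enamine-type C=C, which should react far faster than the arene, cleaves it to the α-keto aldehyde and DMF; this route to the glyoxal is non-acidic, whereas hot aqueous selenous acid would endanger the aryl MOM ether.

Step 7
Reactants: 9 dimethyl (2-oxopropyl)phosphonate; 10 prenyl bromide (1-bromo-3-methylbut-2-ene)
Product: 11 dimethyl (6-methyl-2-oxohept-5-en-3-yl)phosphonate (racemic)
Conditions: NaH (1.0 equiv), THF/DMF, 0 °C; then 10, 0 °C → rt
Reagents that add atoms: none
Why: SN2 alkylation of the sodium enolate of a β-ketophosphonate by an allylic bromide goes cleanly at carbon (a ketone-stabilised phosphorus ylide could alkylate at oxygen instead); the new stereocentre forms as a racemate and disappears in step 8.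

Step 8
Reactants: 8 2-Ar-2-oxoacetaldehyde; 11 dimethyl (6-methyl-2-oxohept-5-en-3-yl)phosphonate
Product: 12 (2E)-1-Ar-3-(3-methylbut-2-en-1-yl)pent-2-ene-1,4-dione
Conditions: 11, NaH, THF, 0 °C; then 8, −20 → 0 °C
Reagents that add atoms: none
Why: Horner–Wadsworth–Emmons olefination of the unhindered, non-enolisable aldehyde (the shielded aroyl ketone should not react); reversible addition should funnel through the less crowded oxaphosphetane to the E-alkene, aroyl trans to acetyl, and no free base remains to isomerise the product.

Step 9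
Reactants: 12 (2E)-1-Ar-3-(3-methylbut-2-en-1-yl)pent-2-ene-1,4-dione; 13 dimethyl malonate
Product: 15 methyl rac-(1S,5R,6R)-6-(ArCO)-2-hydroxy-5-(3-methylbut-2-en-1-yl)-4-oxocyclohex-2-ene-1-carboxylate, via Michael adduct 14 (not isolated)
Conditions: 13 (1.3 equiv), NaOMe (1.2 equiv), MeOH, 0 °C; add 12, 0 °C → 65 °C; then 1 M HCl to pH 3–4, 0 °C
Reagents that add atoms: none
Why: Sodium dimethyl malonate adds in a Michael reaction to the alkene CH of 12 (β to the acetyl group, α to the aroyl group) to give 14; proton transfer then forms the acetyl methyl enolate, which acylates one malonate ester and expels methoxide. This is the classical malonate Michael–Claisen annulation that turns enones into cyclohexane-1,3-dione carboxylates, applied here to an enedione. The single ring closes by a 6-(enolexo)-exo-trig acylation and is pulled to completion by deprotonation of the 1,3-dione formed. The three sp3 ring carbons C1, C5 and C6 are epimerisable under methoxide and should settle with the aroyl group trans to both neighbours; they are racemic and are erased in step 10, so no stereocontrol is needed. The step needs regioselective conjugate addition, secured because the other alkene carbon already carries the prenyl chain and the acetyl group and is sterically closed, and it needs ring closure on the ester instead of a five-membered aldol, secured because the aroyl carbonyl is flanked by two ortho substituents and is inaccessible.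

Step 10
Reactants: 15 methyl rac-(1S,5R,6R)-6-(ArCO)-2-hydroxy-5-(3-methylbut-2-en-1-yl)-4-oxocyclohex-2-ene-1-carboxylate
Product: 18 methyl 2-(ArCO)-4,6-dihydroxy-3-(3-methylbut-2-en-1-yl)benzoate, via selenide 16 (not isolated), via selenoxide 17 (not isolated)
Conditions: LDA (2.3 equiv), THF, −78 → −40 °C; PhSeBr (1.05 equiv), −78 °C; then mCPBA (1.0 equiv), CH2Cl2, −78 °C; pyridine, → rt
Reagents that add atoms: none
Why: Selenoxide dehydrogenation: the dianion of the vinylogous acid should take up selenium at its more basic terminus C1, anti to the neighbouring aroyl group and therefore syn to H-6, and oxidation at selenium followed by syn-elimination gives a cyclohexadienone that tautomerises to the resorcylate; the prenyl group should survive because selenium is delivered to a carbanion at −78 °C and the peracid is consumed by selenium before it can reach the alkene, which halogen or quinone dehydrogenation would not spare.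

Step 11
Reactants: 18 methyl 2-(ArCO)-4,6-dihydroxy-3-(3-methylbut-2-en-1-yl)benzoate
Product: 19 methyl 2-(ArCO)-4,6-bis(methoxymethoxy)-3-(3-methylbut-2-en-1-yl)benzoate
Conditions: NaH (2.5 equiv), DMF, 0 °C; MOMCl, 0 °C → rt
Reagents that add atoms: chloromethyl methyl ether, COCCl
Why: Double Williamson-type O-alkylation of the bis-phenoxide; the sodium salt in DMF is reactive enough to cap the hydrogen-bonded salicylate hydroxyl as well.

Step 12
Reactants: 19 methyl 2-(ArCO)-4,6-bis(methoxymethoxy)-3-(3-methylbut-2-en-1-yl)benzoate
Product: 20 Ar[2-(hydroxymethyl)-3,5-bis(methoxymethoxy)-6-(3-methylbut-2-en-1-yl)phenyl]methanol (racemic)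
Conditions: LiAlH4 (excess), THF, 0 °C → rt; aq. NaOH work-up
Reagents that add atoms: none
Why: Exhaustive hydride reduction takes the ester to the primary alcohol and the diaryl ketone to the benzhydrol (through the phthalide if the ketone reacts first), which avoids any need to distinguish the two carbonyl groups; the carbinol centre is racemic and is removed in step 13.

Step 13
Reactants: 20 Ar[2-(hydroxymethyl)-3,5-bis(methoxymethoxy)-6-(3-methylbut-2-en-1-yl)phenyl]methanol
Product: 21 2-(ArCO)-4,6-bis(methoxymethoxy)-3-(3-methylbut-2-en-1-yl)benzaldehyde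
Conditions: (COCl)2, DMSO, CH2Cl2, −78 °C; then Et3N, −78 → 0 °C
Reagents that add atoms: none
Why: Swern oxidation: both hydroxyls are converted to alkoxysulfonium ions before base is added, so aldehyde and ketone appear together and the hydroxy-aldehyde that would close to a lactol and be over-oxidised to a phthalide is never present.

Step 14
Reactants: 21 2-(ArCO)-4,6-bis(methoxymethoxy)-3-(3-methylbut-2-en-1-yl)benzaldehyde
Product: 22 Pestalone B, 2-(3-bromo-2-hydroxy-6-methoxy-4-methylbenzoyl)-4,6-dihydroxy-3-(3-methylbut-2-en-1-yl)benzaldehyde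
Conditions: 3 M aq. HCl, MeOH/THF, rt → 40 °C
Reagents that add atoms: none
Why: Acid-catalysed acetal exchange removes the three aryl MOM ethers as dimethoxymethane, and dilute acid at modest temperature should stop short of acid-mediated chroman closure of the prenyl group onto the C5' hydroxyl.

Compound list
1 | 3,5-dimethoxytoluene | COc1cc(C)cc(OC)c1 | starting material
2 | (2,6-dimethoxy-4-methylphenyl)lithium, formed in situ | [Li]c1c(OC)cc(C)cc1OC | intermediate
3 | 1-(2,6-dimethoxy-4-methylphenyl)ethan-1-one | CC(=O)c1c(OC)cc(C)cc1OC | intermediate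
4 | 1-(3-bromo-2,6-dimethoxy-4-methylphenyl)ethan-1-one | CC(=O)c1c(OC)cc(C)c(Br)c1OC | intermediate
5 | 1-(3-bromo-2-hydroxy-6-methoxy-4-methylphenyl)ethan-1-one | CC(=O)c1c(OC)cc(C)c(Br)c1O | intermediate
6 | 1-[3-bromo-6-methoxy-2-(methoxymethoxy)-4-methylphenyl]ethan-1-one | CC(=O)c1c(OC)cc(C)c(Br)c1OCOC | intermediate
7 | (2E)-1-[3-bromo-6-methoxy-2-(methoxymethoxy)-4-methylphenyl]-3-(dimethylamino)prop-2-en-1-one | CN(C)/C=C/C(=O)c1c(OC)cc(C)c(Br)c1OCOC | intermediate
8 | 2-[3-bromo-6-methoxy-2-(methoxymethoxy)-4-methylphenyl]-2-oxoacetaldehyde | O=CC(=O)c1c(OC)cc(C)c(Br)c1OCOC | intermediate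
9 | dimethyl (2-oxopropyl)phosphonate | COP(=O)(OC)CC(C)=O | starting material
10 | prenyl bromide (1-bromo-3-methylbut-2-ene) | CC(C)=CCBr | starting material
11 | dimethyl (6-methyl-2-oxohept-5-en-3-yl)phosphonate, racemic | COP(=O)(OC)C(CC=C(C)C)C(C)=O | intermediate
12 | (2E)-1-[3-bromo-6-methoxy-2-(methoxymethoxy)-4-methylphenyl]-3-(3-methylbut-2-en-1-yl)pent-2-ene-1,4-dione | CC(=O)/C(CC=C(C)C)=C/C(=O)c1c(OC)cc(C)c(Br)c1OCOC | intermediate
13 | dimethyl malonate | COC(=O)CC(=O)OC | starting material
14 | dimethyl 2-{1-[3-bromo-6-methoxy-2-(methoxymethoxy)-4-methylphenyl]-3-(3-methylbut-2-en-1-yl)-1,4-dioxopentan-2-yl}propanedioate, diastereomer mixture, formed in situ | COC(=O)C(C(=O)OC)C(C(=O)c1c(OC)cc(C)c(Br)c1OCOC)C(CC=C(C)C)C(C)=O | intermediate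
15 | methyl rac-(1S,5R,6R)-6-[3-bromo-6-methoxy-2-(methoxymethoxy)-4-methylbenzoyl]-2-hydroxy-5-(3-methylbut-2-en-1-yl)-4-oxocyclohex-2-ene-1-carboxylate (aroyl trans to both neighbours; one enantiomer drawn) | COC(=O)[C@@H]1C(O)=CC(=O)[C@H](CC=C(C)C)[C@H]1C(=O)c1c(OC)cc(C)c(Br)c1OCOC | intermediate
16 | methyl 6-[3-bromo-6-methoxy-2-(methoxymethoxy)-4-methylbenzoyl]-2-hydroxy-5-(3-methylbut-2-en-1-yl)-4-oxo-1-(phenylselanyl)cyclohex-2-ene-1-carboxylate, formed in situ | COC(=O)C1([Se]c2ccccc2)C(O)=CC(=O)C(CC=C(C)C)C1C(=O)c1c(OC)cc(C)c(Br)c1OCOC | intermediate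
17 | the Se-oxide of 16 (1-benzeneseleninyl compound), formed in situ | COC(=O)C1([Se](=O)c2ccccc2)C(O)=CC(=O)C(CC=C(C)C)C1C(=O)c1c(OC)cc(C)c(Br)c1OCOC | intermediate
18 | methyl 2-[3-bromo-6-methoxy-2-(methoxymethoxy)-4-methylbenzoyl]-4,6-dihydroxy-3-(3-methylbut-2-en-1-yl)benzoate | COC(=O)c1c(O)cc(O)c(CC=C(C)C)c1C(=O)c1c(OC)cc(C)c(Br)c1OCOC | intermediate
19 | methyl 2-[3-bromo-6-methoxy-2-(methoxymethoxy)-4-methylbenzoyl]-4,6-bis(methoxymethoxy)-3-(3-methylbut-2-en-1-yl)benzoate | COC(=O)c1c(OCOC)cc(OCOC)c(CC=C(C)C)c1C(=O)c1c(OC)cc(C)c(Br)c1OCOC | intermediate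
20 | [3-bromo-6-methoxy-2-(methoxymethoxy)-4-methylphenyl][2-(hydroxymethyl)-3,5-bis(methoxymethoxy)-6-(3-methylbut-2-en-1-yl)phenyl]methanol, racemic | OCc1c(OCOC)cc(OCOC)c(CC=C(C)C)c1C(O)c1c(OC)cc(C)c(Br)c1OCOC | intermediate
21 | 2-[3-bromo-6-methoxy-2-(methoxymethoxy)-4-methylbenzoyl]-4,6-bis(methoxymethoxy)-3-(3-methylbut-2-en-1-yl)benzaldehyde | O=Cc1c(OCOC)cc(OCOC)c(CC=C(C)C)c1C(=O)c1c(OC)cc(C)c(Br)c1OCOC | intermediate
22 | Pestalone B, 2-(3-bromo-2-hydroxy-6-methoxy-4-methylbenzoyl)-4,6-dihydroxy-3-(3-methylbut-2-en-1-yl)benzaldehyde (achiral) | COc1cc(C)c(Br)c(O)c1C(=O)c1c(C=O)c(O)cc(O)c1CC=C(C)C | target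

Total step count: 14.
Longest linear sequence: 13 steps (1 to 22 through steps 1–6 and 8–14; step 7 is the side branch).

Steps most likely to fail

Step 9. What may go wrong: methoxide or the malonate anion removes a proton from the doubly allylic CH2 of the prenyl chain (γ to the aroyl carbonyl) so that the alkene migrates out of conjugation before addition, or the adduct reverts or closes by aldol reaction instead of acylation. Fallback: separate the two bond formations. Setting out from 12, conjugate addition of 13 under solid–liquid phase transfer (K2CO3, Bu4NBr, toluene, 0 °C), where only a trace of weakly basic malonate ion pair is present, should allow the Michael adduct 14 to be isolated. The ring is then closed on its own with t-BuOK in THF at 0 °C, an irreversible acylation in an aprotic medium, which comes back to the route at 15. No compound outside the list is made (F0).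

Step 10. What may go wrong: the second deprotonation takes place at an unproductive site, or electrophilic selenium species add to the trisubstituted alkene or attack the newly formed electron-rich arene. Fallback: oxidise a neutral dienol ether in place of an enolate. Setting out from 15, TBSOTf and Et3N (CH2Cl2, −78 → 0 °C) should give methyl 6-(ArCO)-2,4-bis(tert-butyldimethylsilyloxy)-5-(3-methylbut-2-en-1-yl)cyclohexa-1,3-diene-1-carboxylate F1. DDQ (1.05 equiv, 2,6-lutidine, CH2Cl2, 0 °C) should take hydride from this doubly oxygen-stabilised diene much faster than from the prenyl chain and give methyl 2-(ArCO)-4,6-bis(tert-butyldimethylsilyloxy)-3-(3-methylbut-2-en-1-yl)benzoate F2, so that no free ortho-prenyl phenol meets the quinone. TBAF buffered with AcOH (THF, 0 °C) then comes back to the route at 18.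

Step 3. What may go wrong: loss of regiocontrol in the ether cleavage (attack at the C6 methoxy group) or double demethylation. Fallback: change the order so that the ether cleavage needs no selectivity. Setting out from 3, whose two methoxy groups are equivalent, BCl3 (CH2Cl2, −78 → 0 °C) gives 1-(2-hydroxy-6-methoxy-4-methylphenyl)ethan-1-one F3. Amine-mediated ortho-bromination of the phenol (NBS, catalytic i-Pr2NH, CH2Cl2, 0 °C), in which a hydrogen-bonded N-bromoamine delivers bromine next to the hydroxyl, then comes back to the route at 5, bypassing 4.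

Further compounds
F0 | step 9 | none | none
F1 | step 10 | methyl 6-[3-bromo-6-methoxy-2-(methoxymethoxy)-4-methylbenzoyl]-2,4-bis(tert-butyldimethylsilyloxy)-5-(3-methylbut-2-en-1-yl)cyclohexa-1,3-diene-1-carboxylate, racemic | COC(=O)C1=C(O[Si](C)(C)C(C)(C)C)C=C(O[Si](C)(C)C(C)(C)C)C(CC=C(C)C)C1C(=O)c1c(OC)cc(C)c(Br)c1OCOC
F2 | step 10 | methyl 2-[3-bromo-6-methoxy-2-(methoxymethoxy)-4-methylbenzoyl]-4,6-bis(tert-butyldimethylsilyloxy)-3-(3-methylbut-2-en-1-yl)benzoate | COC(=O)c1c(O[Si](C)(C)C(C)(C)C)cc(O[Si](C)(C)C(C)(C)C)c(CC=C(C)C)c1C(=O)c1c(OC)cc(C)c(Br)c1OCOC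
F3 | step 3 | 1-(2-hydroxy-6-methoxy-4-methylphenyl)ethan-1-one | CC(=O)c1c(OC)cc(C)cc1O
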